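## Structural features

The target is an isoflavone: a 4H-chromen-4-one (benzo ring A fused to pyranone ring C) that carries aryl ring B at C3 through the C3–C1' bond. Ring A is of the phloroglucinol type, with free hydroxyl groups at C5 and C7 and hydrogen at C6 and C8, the C5 hydroxyl being hydrogen-bonded to the C4 carbonyl. Ring B is pentasubstituted, with methoxy groups at C2', C4' and C6', a free hydroxyl at C3' and a single hydrogen at C5', so that C1' is flanked by two ortho methoxy groups and the C3–C1' bond is crowded and twisted. There is no stereocentre and no configurationally stable axis is implied, so the problem is one of connectivity and of telling three phenols from three methyl ethers. Fragile points are the very electron-rich ring B (a 2,4,6-trimethoxyphenol, easily oxidised and easily attacked by electrophiles at C5'), the electrophilic C2 of ring C, the reducible C2=C3 bond and aryl ethers ortho to a carbonyl group under Lewis acids. The real difficulty is to fuse ring C onto ring A in the right orientation to the C5 and C7 oxygens while the crowded, sensitive ring B already sits on C3, without strong acid, oxidant or a hindered cross-coupling. The key step exploits the fact that C8a (bearing O1) and C4a (bearing the C4 carbonyl) are neighbours on ring A and that C4a lies ortho to the C5 oxygen: both substituents are delivered to the two carbons of a 3,5-dialkoxybenzyne, whose C3 alkoxy group decides which carbon takes oxygen and which takes the acyl carbon. Ring B without its C1' substituent is a 2,4,6-trimethoxyphenol whose two free positions are equivalent by symmetry, which removes any regiochemical question from its functionalisation.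

## Logic of the disconnections

18 to 17: the three O–benzyl bonds at O5, O7 and O3' are cut. Benzyl is chosen because the three phenols must be told apart from three methyl ethers and because it leaves under neutral hydrogenolysis. The gain is that no free phenol is present in any basic or organometallic step. The demand is that the hydrogenolysis spares the C2=C3 bond.

17 to 7 and 14 (through 15 and 16): the bonds C8a–O1, C4a–C4 and O1–C2 are cut, which removes ring C as a whole. The cut is made here because C8a and C4a are the two carbons of an aryne and because the acid 7 already holds C2, C3, C4, O1 and the crowded C3–C1' bond. The gain is the largest available: the target falls into two arene fragments of similar size, each made in a few steps. The demand is threefold: oxygen must add to the aryne carbon remote from the flanking benzyloxy group, the acyl shift must outrun proton capture by the aryl anion, and the phenoxide of 16 must close on the β-carbon with loss of methoxide.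

14 to 8 (through 13, 12, 11, 10 and 9): the O–S bond of the triflate, the C2–Si bond and the carbamate C–O bond are cut. The carbamate is chosen because it directs lithiation to C2, the position between two oxygen substituents, and is then removed in the same flask in which the triflate is made. The gain is that 8 is commercial and symmetrical, so the two ortho positions are the same. The demand is that lithiation beats deprotonation of the benzyl ethers.

7 to 5 (through 6): the ester C–O bond and then the enol ether C=C bond (the future C2=C3) are cut. A methoxymethylene Wittig reaction brings in C2 at the right oxidation level together with its leaving group. The gain is a one-step entry to the β-methoxyacrylate from a ketone. The demand is olefination of a ketone shielded by two ortho methoxy groups.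

5 to 4: the C1'–C bond (the future C3–C1' bond) is cut. The crowded bond is made by electrophilic substitution with a small acyl electrophile on a very activated arene, where steric demand is low. The gain is that the two free positions of 4 are equivalent, so only one product is possible. The demand is that the Lewis acid spares the ethers.

4 to 1 (through 3 and 2): the O–benzyl bond and then the aryl C–O bond are cut, the latter as a Dakin-type oxidation of an aldehyde. The gain is that 1 is a cheap commercial compound. The demand is that the electron-rich phenol 3 is handled without air oxidation.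

## Other disconnections considered

Alternative 1: the deoxybenzoin route, the first that comes to mind. The cut is at C4–C4a and on both sides of C2. Forward, Houben–Hoesch acylation of benzene-1,3,5-triol A1 with arylacetonitrile A2 would give deoxybenzoin A3, and one-carbon insertion (DMF, BF3·OEt2, MsCl) would close ring C to the 3'-O-benzyl isoflavone A4, debenzylated to 18. The chosen plan is preferred on three grounds. The Hoesch step needs HCl and ZnCl2, which threaten the C3' benzyl ether, and the nitrile is hindered by two ortho methoxy groups. The formylating electrophile of the closure would also be offered the free, strongly activated C5' of ring B and C6 and C8 of ring A. A2 needs more steps than 7 from the same arene 4. It is also the route most chemists would draw.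

Alternative 2: the cut is the C3–C1' bond. Forward, Suzuki–Miyaura coupling of 3-iodochromone A5 with boronic acid A6 (Pd(PPh3)4, K2CO3) would give 17 directly. The chosen plan is preferred because A6 is a 2,6-dimethoxy, very electron-rich boronic acid, a class prone to fast protodeboronation under the basic aqueous conditions of the coupling. Transmetalation and reductive elimination to a bond flanked by two ortho methoxy groups and the C4 carbonyl should be slow, and A5 is opened by base at C2. The chosen route makes the C3–C1' bond early, by acylation with a small electrophile.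

Alternative 3: the cut is again the C3–C1' bond, but as a 1,2-aryl shift that mirrors biosynthesis. Forward, 2'-hydroxychalcone A7 would be rearranged oxidatively (Tl(NO3)3, a trivalent thallium salt, in MeOH, or PhI(OAc)2) to acetal A8, which acid would cyclise to 17. The chosen plan is preferred because the migrating ring is so electron-rich that the oxidant should attack it (at the free C5' or by oxidation towards a quinone) in competition with the enone. The styrene part of A7 is twisted by two ortho methoxy groups, which disfavours the aryl-bridged cation. A stoichiometric toxic metal is also avoided.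

Key step: step 9

Assumption: 1 and 8 are taken as commercial; 6, 7 and 16 are carried as E/Z mixtures of the enol ether, since this geometry is erased when ring C closes.

## Route

Step 1
Reactants: 1 2,4,6-trimethoxybenzaldehyde
Product: 3 2,4,6-trimethoxyphenol, via 2,4,6-trimethoxyphenyl formate 2 (not isolated)
Conditions: mCPBA, CH2Cl2, 0 °C to rt; then K2CO3 (cat.), MeOH, rt, under N2
Reagents that add atoms: 3-chloroperoxybenzoic acid (mCPBA), OOC(=O)c1cccc(Cl)c1
Why: Dakin-type Baeyer–Villiger oxidation; the very electron-rich aryl group migrates in preference to hydrogen, and the aryl formate is cleaved by methanolysis. The phenol should be kept under inert gas and used at once.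

Step 2
Reactants: 3 2,4,6-trimethoxyphenol
Product: 4 2-(benzyloxy)-1,3,5-trimethoxybenzene
Conditions: BnBr, K2CO3, DMF, rt
Reagents that add atoms: benzyl bromide, BrCc1ccccc1
Why: Williamson ether synthesis on a phenoxide; O-alkylation masks the oxidation-prone phenol for the rest of the route.

Step 3
Reactants: 4 2-(benzyloxy)-1,3,5-trimethoxybenzene
Product: 5 methyl 2-[3-(benzyloxy)-2,4,6-trimethoxyphenyl]-2-oxoacetate
Conditions: ClCOCO2Me, TiCl4, CH2Cl2, −78 to −20 °C; aqueous work-up
Reagents that add atoms: methyl chlorooxoacetate, COC(=O)C(Cl)=O
Why: Friedel–Crafts acylation; the two free ring positions of 4 are equivalent by symmetry and each is ortho, ortho and para to a methoxy group, so one product is expected. The ketoester deactivates the ring against a second acylation, and the low temperature should spare the ethers.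

Step 4
Reactants: 5 methyl 2-[3-(benzyloxy)-2,4,6-trimethoxyphenyl]-2-oxoacetate
Product: 6 methyl 2-[3-(benzyloxy)-2,4,6-trimethoxyphenyl]-3-methoxyprop-2-enoate (E/Z mixture)
Conditions: Ph3P(CH2OMe)Cl, KOtBu, THF, 0 °C to rt
Reagents that add atoms: (methoxymethyl)triphenylphosphonium chloride, COC[P+](c1ccccc1)(c1ccccc1)c1ccccc1.[Cl-]
Why: Wittig methoxymethylenation of an α-keto ester, the standard entry to β-methoxyacrylates; the ketone is activated by the neighbouring ester and cannot enolise. The alkene geometry is of no consequence.

Step 5
Reactants: 6 methyl 2-[3-(benzyloxy)-2,4,6-trimethoxyphenyl]-3-methoxyprop-2-enoate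
Product: 7 2-[3-(benzyloxy)-2,4,6-trimethoxyphenyl]-3-methoxyprop-2-enoic acid (E/Z mixture)
Conditions: LiOH, THF/MeOH/H2O, 50 °C; then dilute HCl to pH 3–4, 0 °C
Reagents that add atoms: lithium hydroxide, [Li+].[OH-]
Why: saponification of a methyl ester; the push-pull enol ether is stable to hydroxide and to brief cold dilute acid. Warming is planned because the ester is hindered.

Step 6
Reactants: 8 3,5-bis(benzyloxy)phenol
Product: 9 3,5-bis(benzyloxy)phenyl N-isopropylcarbamate
Conditions: i-PrNCO, Et3N (cat.), CH2Cl2, rt
Reagents that add atoms: isopropyl isocyanate, CC(C)N=C=O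
Why: base-catalysed addition of a phenol to an isocyanate; it installs a strong ortho-directing group that is later removable under mild base.

Step 7
Reactants: 9 3,5-bis(benzyloxy)phenyl N-isopropylcarbamate
Product: 12 3,5-bis(benzyloxy)-2-(trimethylsilyl)phenyl N-isopropylcarbamate, via N-silylated carbamate 10 (not isolated), via N-silylated C-silylated carbamate 11 (not isolated)
Conditions: TBSOTf, TMEDA, Et2O, 0 °C to rt; then n-BuLi, TMEDA, −78 °C; then TMSCl, −78 °C to rt; aq. NaHSO4 work-up
Reagents that add atoms: chlorotrimethylsilane, C[Si](C)(C)Cl; tert-butyldimethylsilyl trifluoromethanesulfonate, CC(C)(C)[Si](C)(C)OS(=O)(=O)C(F)(F)F (its silyl group is carried only by 10 and 11)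
Why: directed ortho-metalation; N-silylation masks the N–H, and lithiation of 10 should occur at C2, where the carbamate and a benzyloxy group cooperate (C2 and C6 are equivalent). Silylation gives 11, and the acidic work-up removes the N-silyl group.

Step 8
Reactants: 12 3,5-bis(benzyloxy)-2-(trimethylsilyl)phenyl N-isopropylcarbamate
Product: 14 3,5-bis(benzyloxy)-2-(trimethylsilyl)phenyl trifluoromethanesulfonate, via 3,5-bis(benzyloxy)-2-(trimethylsilyl)phenol 13 (not isolated)
Conditions: DBU, Et2NH, MeCN, 40 °C; then PhNTf2, rt
Reagents that add atoms: N-phenylbis(trifluoromethanesulfonimide), O=S(=O)(N(c1ccccc1)S(=O)(=O)C(F)(F)F)C(F)(F)F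
Why: E1cB cleavage of the secondary carbamate (the isocyanate is captured by Et2NH) and triflation of the phenoxide in the same flask. The silylphenol 13, which is prone to protodesilylation, is not isolated.

Step 9
Reactants: 7 2-[3-(benzyloxy)-2,4,6-trimethoxyphenyl]-3-methoxyprop-2-enoic acid; 14 3,5-bis(benzyloxy)-2-(trimethylsilyl)phenyl trifluoromethanesulfonate
Product: 17 5,7-bis(benzyloxy)-3-[3-(benzyloxy)-2,4,6-trimethoxyphenyl]-4H-chromen-4-one, via 3,5-bis(benzyloxy)benzyne 15 (not isolated), via hydroxyaryl methoxyvinyl ketone 16 (not isolated)
Conditions: CsF (4 equiv), THF, 125 °C, sealed tube (14 in 1.5-fold excess)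
Reagents that add atoms: none
Why: Fluoride removes the silyl group of 14 and triflate departs to give 15 (triple bond C1–C2, benzyloxy groups at C3 and C5); the carboxylate of 7, formed by fluoride, adds through oxygen to C1, and the aryl anion so formed at C2 attacks the ester carbonyl in a 4-exo-trig closure whose collapse moves the acyl group to carbon and frees the phenoxide of 16. This is the known insertion of an aryne into the C–O bond of a carboxylic acid (carboxylate addition, then anionic Fries-type acyl shift), which with α,β-unsaturated acids is known to continue by oxa-Michael closure to chromanones. Here the phenoxide of 16 adds to the β-carbon of the methoxy enone (6-endo-trig oxa-Michael) and methoxide is expelled (E1cB), so ring C is closed at O1–C2 after C8a–O1 and C4a–C4 have been made in the same flask. No stereocentre is formed, and both enol ether isomers of 7 converge on 17. The step needs one regioselectivity, oxygen at the future C8a and the acyl carbon at the future C4a beside the C5 benzyloxy group: the inductively withdrawing C3–O bond of 15 distorts the aryne so that C1 is the more linear and more electrophilic terminus and the developing charge at C2 lies beside that C–O bond, C2 is also the more hindered site, and the C5 benzyloxy group is too remote to reverse this. It also needs attack of the aryl anion on the carbonyl carbon and not on the β-carbon (which would lead to a 3-arylcoumarin); the methoxy donor deactivates the β-carbon, and the in-plane carbanion is held next to the twisted ester carbonyl. The main competing process, proton capture by the aryl anion to give a plain aryl ester, should be held back by the aprotic medium and by the high temperature that favours the intramolecular acyl shift.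

Step 10
Reactants: 17 5,7-bis(benzyloxy)-3-[3-(benzyloxy)-2,4,6-trimethoxyphenyl]-4H-chromen-4-one
Product: 18 5,7-dihydroxy-3-(3-hydroxy-2,4,6-trimethoxyphenyl)-4H-chromen-4-one (target)
Conditions: H2 (1 atm), 10% Pd/C, EtOAc/MeOH, rt, stopped after uptake of 3 equiv
Reagents that add atoms: none
Why: hydrogenolysis of three aryl benzyl ethers under neutral conditions; methyl ethers are inert, and the C2=C3 bond, a tetrasubstituted-like vinylogous ester shielded by ring B, should be reduced much more slowly than the benzyl ethers are cleaved.

## Compound list

1 | 2,4,6-trimethoxybenzaldehyde | COc1cc(OC)c(C=O)c(OC)c1 | starting material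
2 | 2,4,6-trimethoxyphenyl formate | COc1cc(OC)c(OC=O)c(OC)c1 | intermediate (not isolated)
3 | 2,4,6-trimethoxyphenol | COc1cc(OC)c(O)c(OC)c1 | intermediate
4 | 2-(benzyloxy)-1,3,5-trimethoxybenzene | COc1cc(OC)c(OCc2ccccc2)c(OC)c1 | intermediate
5 | methyl 2-[3-(benzyloxy)-2,4,6-trimethoxyphenyl]-2-oxoacetate | COC(=O)C(=O)c1c(OC)cc(OC)c(OCc2ccccc2)c1OC | intermediate
6 | methyl 2-[3-(benzyloxy)-2,4,6-trimethoxyphenyl]-3-methoxyprop-2-enoate (E/Z mixture) | COC=C(C(=O)OC)c1c(OC)cc(OC)c(OCc2ccccc2)c1OC | intermediate
7 | 2-[3-(benzyloxy)-2,4,6-trimethoxyphenyl]-3-methoxyprop-2-enoic acid (E/Z mixture) | COC=C(C(=O)O)c1c(OC)cc(OC)c(OCc2ccccc2)c1OC | intermediate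
8 | 3,5-bis(benzyloxy)phenol | Oc1cc(OCc2ccccc2)cc(OCc2ccccc2)c1 | starting material
9 | 3,5-bis(benzyloxy)phenyl N-isopropylcarbamate | CC(C)NC(=O)Oc1cc(OCc2ccccc2)cc(OCc2ccccc2)c1 | intermediate
10 | 3,5-bis(benzyloxy)phenyl N-(tert-butyldimethylsilyl)-N-isopropylcarbamate | CC(C)N(C(=O)Oc1cc(OCc2ccccc2)cc(OCc2ccccc2)c1)[Si](C)(C)C(C)(C)C | intermediate (not isolated)
11 | 3,5-bis(benzyloxy)-2-(trimethylsilyl)phenyl N-(tert-butyldimethylsilyl)-N-isopropylcarbamate | CC(C)N(C(=O)Oc1cc(OCc2ccccc2)cc(OCc2ccccc2)c1[Si](C)(C)C)[Si](C)(C)C(C)(C)C | intermediate (not isolated)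
12 | 3,5-bis(benzyloxy)-2-(trimethylsilyl)phenyl N-isopropylcarbamate | CC(C)NC(=O)Oc1cc(OCc2ccccc2)cc(OCc2ccccc2)c1[Si](C)(C)C | intermediate
13 | 3,5-bis(benzyloxy)-2-(trimethylsilyl)phenol | Oc1cc(OCc2ccccc2)cc(OCc2ccccc2)c1[Si](C)(C)C | intermediate (not isolated)
14 | 3,5-bis(benzyloxy)-2-(trimethylsilyl)phenyl trifluoromethanesulfonate | O=S(=O)(Oc1cc(OCc2ccccc2)cc(OCc2ccccc2)c1[Si](C)(C)C)C(F)(F)F | intermediate
15 | 3,5-bis(benzyloxy)benzyne | C1(OCc2ccccc2)=CC(OCc2ccccc2)=CC#C1 | intermediate (not isolated)
16 | 1-[2,4-bis(benzyloxy)-6-hydroxyphenyl]-2-[3-(benzyloxy)-2,4,6-trimethoxyphenyl]-3-methoxyprop-2-en-1-one (E/Z mixture, formed as its phenoxide) | COC=C(C(=O)c1c(O)cc(OCc2ccccc2)cc1OCc1ccccc1)c1c(OC)cc(OC)c(OCc2ccccc2)c1OC | intermediate (not isolated)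
17 | 5,7-bis(benzyloxy)-3-[3-(benzyloxy)-2,4,6-trimethoxyphenyl]-4H-chromen-4-one | O=c1c(-c2c(OC)cc(OC)c(OCc3ccccc3)c2OC)coc2cc(OCc3ccccc3)cc(OCc3ccccc3)c12 | intermediate
18 | 5,7-dihydroxy-3-(3-hydroxy-2,4,6-trimethoxyphenyl)-4H-chromen-4-one | COc1cc(OC)c(-c2coc3cc(O)cc(O)c3c2=O)c(OC)c1O | target

## Step count and risk

Total steps: 10. Longest linear sequence: 7 steps (steps 1, 2, 3, 4, 5, 9, 10). The ring A branch (steps 6, 7, 8) joins at step 9.

Step 9 (key step). The most likely failure is proton capture by the aryl anion before the acyl shift, which would stop the sequence at simple O-arylation; the carbonyl is made less electrophilic by push-pull conjugation and is hindered by ring B. Aryne self-reaction would also consume 14. The fallback sets out from 7 and 8 and returns at 17. Phenol 8 would be iodinated ortho to the hydroxyl group (N-iodosuccinimide, cat. TsOH, MeCN, 0 °C, with removal of any para isomer) to give 3,5-bis(benzyloxy)-2-iodophenol F1. Esterification of 7 with F1 (DCC, DMAP, CH2Cl2) would give 3,5-bis(benzyloxy)-2-iodophenyl 2-[3-(benzyloxy)-2,4,6-trimethoxyphenyl]-3-methoxyprop-2-enoate F2. Iodine–lithium exchange on F2 (t-BuLi, 2 equiv, THF, −100 °C) would generate the same ortho-ester aryl anion stoichiometrically and without a proton source. The anionic Fries-type acyl shift and, on warming, closure of the phenoxide with loss of methoxide should then give 17.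

Step 4. The olefination may be slow or fail because the two ortho methoxy groups shield both faces of the ketone. The fallback sets out from 5 and returns at 6. Reduction (NaBH4, MeOH, 0 °C) would give methyl 2-[3-(benzyloxy)-2,4,6-trimethoxyphenyl]-2-hydroxyacetate F3 (racemic). Ionic deoxygenation (Et3SiH, TFA, CH2Cl2, 0 °C) would give methyl 2-[3-(benzyloxy)-2,4,6-trimethoxyphenyl]acetate F4. Claisen formylation (NaH, HCO2Me, THF) would give methyl 2-[3-(benzyloxy)-2,4,6-trimethoxyphenyl]-3-hydroxyprop-2-enoate F5, and O-methylation (Me2SO4, K2CO3, acetone) would give 6.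

Step 7. Competing deprotonation at a benzylic CH2 of the benzyl ethers (followed by 1,2-Wittig rearrangement), lithiation at C4 between the two benzyloxy groups, or an anionic ortho-Fries shift of the carbamate on warming could erode the yield. The fallback sets out from 8 and returns at 14, replacing steps 6 to 8. Bromination ortho to the hydroxyl group (NBS, CH2Cl2, −78 °C, with removal of any para isomer) would give 3,5-bis(benzyloxy)-2-bromophenol F6. O-Silylation (HMDS, THF, 65 °C) would give [3,5-bis(benzyloxy)-2-bromophenoxy]trimethylsilane F7. Bromine–lithium exchange (n-BuLi, THF, −100 °C) would trigger a retro-Brook shift of silicon from oxygen to carbon, and the resulting phenoxide would be trapped with Tf2O to give 14.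

Step 3. The Lewis acid may cleave the methoxy group ortho to the new carbonyl group or the benzyl ether by chelation-assisted dealkylation. The fallback sets out from 4 and returns at 5. Bromination (NBS, MeCN, 0 °C) at either of the two equivalent free positions would give 2-(benzyloxy)-4-bromo-1,3,5-trimethoxybenzene F8. Bromine–lithium exchange (n-BuLi, THF, −78 °C) and inverse addition to excess dimethyl oxalate would give 5 without any Lewis acid.

Step 10. Over-reduction of the C2=C3 bond to the isoflavanone, or slow cleavage of the crowded C3' benzyl ether that prolongs exposure to hydrogen, is the likely problem; the product is also air-sensitive. The fallback sets out from 17 and returns at 18. It replaces reduction by Lewis-acid debenzylation with a cation scavenger (BCl3, pentamethylbenzene, CH2Cl2, −78 °C), which cannot touch the C2=C3 bond and at this temperature should leave the non-chelated methyl ethers intact.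

## Further compounds

F1 | step 9 | 3,5-bis(benzyloxy)-2-iodophenol | Oc1cc(OCc2ccccc2)cc(OCc2ccccc2)c1I
F2 | step 9 | 3,5-bis(benzyloxy)-2-iodophenyl 2-[3-(benzyloxy)-2,4,6-trimethoxyphenyl]-3-methoxyprop-2-enoate (E/Z mixture) | COC=C(C(=O)Oc1cc(OCc2ccccc2)cc(OCc2ccccc2)c1I)c1c(OC)cc(OC)c(OCc2ccccc2)c1OC
F3 | step 4 | methyl 2-[3-(benzyloxy)-2,4,6-trimethoxyphenyl]-2-hydroxyacetate (racemic) | COC(=O)C(O)c1c(OC)cc(OC)c(OCc2ccccc2)c1OC
F4 | step 4 | methyl 2-[3-(benzyloxy)-2,4,6-trimethoxyphenyl]acetate | COC(=O)Cc1c(OC)cc(OC)c(OCc2ccccc2)c1OC
F5 | step 4 | methyl 2-[3-(benzyloxy)-2,4,6-trimethoxyphenyl]-3-hydroxyprop-2-enoate (E/Z mixture) | COC(=O)C(=CO)c1c(OC)cc(OC)c(OCc2ccccc2)c1OC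
F6 | step 7 | 3,5-bis(benzyloxy)-2-bromophenol | Oc1cc(OCc2ccccc2)cc(OCc2ccccc2)c1Br
F7 | step 7 | [3,5-bis(benzyloxy)-2-bromophenoxy]trimethylsilane | C[Si](C)(C)Oc1cc(OCc2ccccc2)cc(OCc2ccccc2)c1Br
F8 | step 3 | 2-(benzyloxy)-4-bromo-1,3,5-trimethoxybenzene | COc1cc(OC)c(OCc2ccccc2)c(OC)c1Br
F0 | step 10 | none | none
A1 | alternative 1 | benzene-1,3,5-triol | Oc1cc(O)cc(O)c1
A2 | alternative 1 | 2-[3-(benzyloxy)-2,4,6-trimethoxyphenyl]acetonitrile | N#CCc1c(OC)cc(OC)c(OCc2ccccc2)c1OC
A3 | alternative 1 | 2-[3-(benzyloxy)-2,4,6-trimethoxyphenyl]-1-(2,4,6-trihydroxyphenyl)ethan-1-one | O=C(Cc1c(OC)cc(OC)c(OCc2ccccc2)c1OC)c1c(O)cc(O)cc1O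
A4 | alternative 1 | 3-[3-(benzyloxy)-2,4,6-trimethoxyphenyl]-5,7-dihydroxy-4H-chromen-4-one | O=c1c(-c2c(OC)cc(OC)c(OCc3ccccc3)c2OC)coc2cc(O)cc(O)c12
A5 | alternative 2 | 5,7-bis(benzyloxy)-3-iodo-4H-chromen-4-one | O=c1c(I)coc2cc(OCc3ccccc3)cc(OCc3ccccc3)c12
A6 | alternative 2 | [3-(benzyloxy)-2,4,6-trimethoxyphenyl]boronic acid | OB(O)c1c(OC)cc(OC)c(OCc2ccccc2)c1OC
A7 | alternative 3 | (E)-1-[2,4-bis(benzyloxy)-6-hydroxyphenyl]-3-[3-(benzyloxy)-2,4,6-trimethoxyphenyl]prop-2-en-1-one | O=C(/C=C/c1c(OC)cc(OC)c(OCc2ccccc2)c1OC)c1c(O)cc(OCc2ccccc2)cc1OCc1ccccc1
A8 | alternative 3 | 1-[2,4-bis(benzyloxy)-6-hydroxyphenyl]-2-[3-(benzyloxy)-2,4,6-trimethoxyphenyl]-3,3-dimethoxypropan-1-one (racemic) | COC(OC)C(C(=O)c1c(O)cc(OCc2ccccc2)cc1OCc1ccccc1)c1c(OC)cc(OC)c(OCc2ccccc2)c1OC
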